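**Strategy.** The route rests on cutting, in each 1,4-benzodioxane, the aryl C–O bond between the benzylic oxygen and the arene carbon meta to the ring substituent: O7′ (on the carbon bearing catechol ring C) to C3 of central ring B, and likewise O7 to C3 of the propenyl-bearing ring A. These bonds touch no stereocentre, so all four stereocentres are set beforehand in an open chain by two auxiliary-controlled syn-aldol reactions of aryloxyacetyl imides. The key step then closes both dioxane rings in one operation by twofold intramolecular palladium-catalysed C–O coupling of a bis(2-bromoaryl ether) diol, with retention at both carbinol carbons.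

Key step: step 8

Remark (locants): ring A is the arene bearing the propenyl chain, ring B the central arene, ring C the catechol ring. C7–C8–C9 is the three-carbon unit between rings A and B (C7 benzylic on ring B, C8 bound to O4 of ring A, C9 the CH2O carbon). C7′–C8′–C9′ is the unit between rings B and C (C7′ benzylic on ring C, C8′ bound to O4 of ring B). The target is (7R,8R,7′S,8′S), with both dioxane rings trans.

Remark (assumption): both enantiomers of 4-benzyl-3-(chloroacetyl)-1,3-oxazolidin-2-one are taken as catalogue compounds.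

**Step 1**
Reactants: 1 3-bromo-4-hydroxybenzaldehyde; 2 ethyl (triphenylphosphoranylidene)acetate
Product: 3 ethyl (E)-3-(3-bromo-4-hydroxyphenyl)prop-2-enoate
Conditions: toluene, 90 °C
Reagents that add atoms: none
Why: Wittig olefination with an ester-stabilised ylide is E-selective and tolerates the free phenol, so the E-enoate that later becomes the allylic alcohol should form directly.

**Step 2**
Reactants: 3 ethyl (E)-3-(3-bromo-4-hydroxyphenyl)prop-2-enoate; 4 (4S)-4-benzyl-3-(chloroacetyl)-1,3-oxazolidin-2-one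
Product: 5 imide A, ethyl (E)-3-[3-bromo-4-[2-[(4S)-4-benzyl-2-oxo-1,3-oxazolidin-3-yl]-2-oxoethoxy]phenyl]prop-2-enoate
Conditions: K2CO3, DMF, 25 °C
Reagents that add atoms: none
Why: Williamson ether synthesis, in which the phenoxide displaces chloride from the strongly SN2-activated α-chloro imide, whereas acyl transfer to the weakly basic phenoxide is reversible and uphill.

**Step 3**
Reactants: 1 3-bromo-4-hydroxybenzaldehyde; 6 (4R)-4-benzyl-3-(chloroacetyl)-1,3-oxazolidin-2-one
Product: 7 imide B, 3-bromo-4-[2-[(4R)-4-benzyl-2-oxo-1,3-oxazolidin-3-yl]-2-oxoethoxy]benzaldehyde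
Conditions: K2CO3, DMF, 25 °C
Reagents that add atoms: none
Why: Williamson ether synthesis as in step 2; the aldehyde is inert to carbonate and is kept as the acceptor for the first aldol reaction.

**Step 4**
Reactants: 8 3,4-dihydroxybenzaldehyde
Product: 9 3,4-bis(tert-butyldimethylsilyloxy)benzaldehyde
Conditions: TBSCl (2.4 equiv), imidazole, DMF, 25 °C
Reagents that add atoms: tert-butyldimethylsilyl chloride, CC(C)(C)[Si](C)(C)Cl
Why: Imidazole-promoted silylation caps both catechol hydroxyls as fluoride-labile aryl silyl ethers that should survive boron enolates, borohydride, carbonate base and iBu2AlH.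

**Step 5**
Reactants: 5 imide A; 7 imide B; 9 3,4-bis(tert-butyldimethylsilyloxy)benzaldehyde
Product: 14 bis-aldol adduct (7R,8S,7′S,8′R), via Z-dibutylboron enolate of imide A 10 (not isolated), via C7-O-dibutylborinate of the mono-aldol adduct 11 (not isolated), via Z-dibutylboron enolate of the mono-aldolate 12 (not isolated), via bis(dibutylborinate) of the bis-aldol adduct 13 (not isolated)
Conditions: 5 (1.05 equiv), Bu2BOTf (1.05 equiv), iPr2NEt, CH2Cl2, 0 °C; 7 (1.0 equiv), −78 to 0 °C; Bu2BOTf (1.2 equiv), iPr2NEt, 0 °C; 9 (1.5 equiv), −78 to 0 °C; pH 7 buffer, MeOH, H2O2, 0 °C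
Reagents that add atoms: none
Why: Two consecutive Evans syn-aldol reactions, each Z-boron enolate reacting through a Zimmerman–Traxler chair on the face opposite the auxiliary benzyl group, so the (4S) auxiliary sets (7R,8S) and the (4R) auxiliary sets (7′S,8′R); the first aldolate stays masked as its borinate and the now α-branched first imide should not enolise again.

**Step 6**
Reactants: 14 bis-aldol adduct
Product: 15 tetraol (7R,8R,7′S,8′S)
Conditions: NaBH4, THF/H2O, 0 to 25 °C
Reagents that add atoms: none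
Why: Borohydride reductive cleavage of N-acyl oxazolidinones releases both auxiliaries and gives the two primary alcohols without touching the conjugated ethyl ester or the stereocentres (the descriptors at C8 and C8′ change only because C9 and C9′ drop in CIP rank).

**Step 7**
Reactants: 15 tetraol
Product: 16 9,9′-bis-O-(tert-butyldiphenylsilyl) diol (7R,8R,7′S,8′S)
Conditions: TBDPSCl (2.2 equiv), imidazole, CH2Cl2, 0 °C
Reagents that add atoms: tert-butyl(chloro)diphenylsilane, CC(C)(C)[Si](Cl)(c1ccccc1)c1ccccc1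
Why: Sterically controlled silylation, in which the bulky silyl chloride should react only at the two primary hydroxyls and leave the benzylic C7 and C7′ hydroxyls free; this bulky group is also not expected to migrate to a neighbouring alkoxide in the next step.

**Step 8**
Reactants: 16 9,9′-bis-O-(tert-butyldiphenylsilyl) diol
Product: 19 silyl-protected bis(benzodioxane) ethyl ester (7R,8R,7′S,8′S), via A-ring-fused mono-dioxane bromo alcohol 17 (not isolated), via B-ring-fused mono-dioxane bromo alcohol 18 (not isolated)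
Conditions: Pd(OAc)2 (10 mol %), 2-(di-tert-butylphosphino)-1,1′-binaphthyl (12 mol %), Cs2CO3, toluene, 80 °C
Reagents that add atoms: none
Why: Zerovalent palladium, formed from Pd(OAc)2 and the bulky electron-rich biaryl phosphine, inserts into each aryl C–Br bond; the neighbouring secondary hydroxyl is deprotonated by Cs2CO3 and binds the metal, and C–O reductive elimination forms the O7′–C3(ring B) and O7–C3(ring A) bonds. The closest known reaction type is the Buchwald–Hartwig-type intramolecular etherification of 2-bromoaryl ethers of 1,2-diols to 1,4-benzodioxanes. Each dioxane ring closes in a six-membered exo mode through a seven-membered aryl(alkoxo)palladium chelate. No stereocentre is created: C7 and C7′ keep their configuration because their C–O bonds are never broken, so the syn-aldol relationship becomes the trans-2,3 arrangement in both rings. The step needs the benzylic oxygen, not the C9 or C9′ oxygen (which would close an isomeric six-membered ring), to attack, and this is secured by the silyl ethers on the primary positions. It also needs reductive elimination to outrun β-hydride elimination of the benzylic palladium alkoxide, which the hindered ligand should secure, and no crossed closure is possible because each alkoxide can reach only the bromide ortho to its own ether oxygen.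

**Step 9**
Reactants: 19 silyl-protected bis(benzodioxane) ethyl ester
Product: 20 silyl-protected allylic alcohol
Conditions: iBu2AlH, CH2Cl2, −78 °C; aqueous potassium sodium tartrate
Reagents that add atoms: none
Why: 1,2-Reduction of the α,β-unsaturated ester by the aluminium hydride at low temperature should give the E-allylic alcohol without conjugate reduction, the silyl and aryl ethers being inert.

**Step 10**
Reactants: 20 silyl-protected allylic alcohol
Product: 21 target, (E)-3-[(2R,3R)-3-[(2S,3S)-3-(3,4-dihydroxyphenyl)-2-(hydroxymethyl)-2,3-dihydro-1,4-benzodioxin-6-yl]-2-(hydroxymethyl)-2,3-dihydro-1,4-benzodioxin-6-yl]prop-2-en-1-ol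
Conditions: Bu4NF, AcOH, degassed THF, 0 to 25 °C
Reagents that add atoms: none
Why: Fluoride-mediated desilylation should cleave the two aryl and the two primary alkyl silyl ethers in one operation, the acetic acid buffer keeping the liberated catechol protonated and sparing the allylic alcohol.

**Compound list**

1 | 3-bromo-4-hydroxybenzaldehyde | O=Cc1ccc(O)c(Br)c1 | starting material
2 | ethyl (triphenylphosphoranylidene)acetate | CCOC(=O)C=P(c1ccccc1)(c1ccccc1)c1ccccc1 | starting material
3 | ethyl (E)-3-(3-bromo-4-hydroxyphenyl)prop-2-enoate | CCOC(=O)/C=C/c1ccc(O)c(Br)c1 | intermediate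
4 | (4S)-4-benzyl-3-(chloroacetyl)-1,3-oxazolidin-2-one | O=C(CCl)N1[C@@H](Cc2ccccc2)COC1=O | starting material
5 | imide A, ethyl (E)-3-[3-bromo-4-[2-[(4S)-4-benzyl-2-oxo-1,3-oxazolidin-3-yl]-2-oxoethoxy]phenyl]prop-2-enoate | CCOC(=O)/C=C/c1ccc(OCC(=O)N2[C@@H](Cc3ccccc3)COC2=O)c(Br)c1 | intermediate
6 | (4R)-4-benzyl-3-(chloroacetyl)-1,3-oxazolidin-2-one | O=C(CCl)N1[C@H](Cc2ccccc2)COC1=O | starting material
7 | imide B, 3-bromo-4-[2-[(4R)-4-benzyl-2-oxo-1,3-oxazolidin-3-yl]-2-oxoethoxy]benzaldehyde | O=Cc1ccc(OCC(=O)N2[C@H](Cc3ccccc3)COC2=O)c(Br)c1 | intermediate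
8 | 3,4-dihydroxybenzaldehyde | O=Cc1ccc(O)c(O)c1 | starting material
9 | 3,4-bis(tert-butyldimethylsilyloxy)benzaldehyde | O=Cc1ccc(O[Si](C)(C)C(C)(C)C)c(O[Si](C)(C)C(C)(C)C)c1 | intermediate
10 | Z-dibutylboron enolate of imide A (aryloxy and boryloxy groups cis) | CCOC(=O)/C=C/c1ccc(O/C=C(\OB(CCCC)CCCC)N2[C@@H](Cc3ccccc3)COC2=O)c(Br)c1 | intermediate
11 | C7-O-dibutylborinate of the (7R,8S) mono-aldol adduct of imide A with the aldehyde of imide B | CCOC(=O)/C=C/c1ccc(O[C@H](C(=O)N2[C@@H](Cc3ccccc3)COC2=O)[C@H](OB(CCCC)CCCC)c2ccc(OCC(=O)N3[C@H](Cc4ccccc4)COC3=O)c(Br)c2)c(Br)c1 | intermediate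
12 | Z-dibutylboron enolate (on the ring B aryloxyacetyl imide) of mono-aldolate 11 | CCOC(=O)/C=C/c1ccc(O[C@H](C(=O)N2[C@@H](Cc3ccccc3)COC2=O)[C@H](OB(CCCC)CCCC)c2ccc(O/C=C(\OB(CCCC)CCCC)N3[C@H](Cc4ccccc4)COC3=O)c(Br)c2)c(Br)c1 | intermediate
13 | C7,C7′-bis(O-dibutylborinate) of bis-aldol adduct 14 | CCOC(=O)/C=C/c1ccc(O[C@H](C(=O)N2[C@@H](Cc3ccccc3)COC2=O)[C@H](OB(CCCC)CCCC)c2ccc(O[C@@H](C(=O)N3[C@H](Cc4ccccc4)COC3=O)[C@@H](OB(CCCC)CCCC)c3ccc(O[Si](C)(C)C(C)(C)C)c(O[Si](C)(C)C(C)(C)C)c3)c(Br)c2)c(Br)c1 | intermediate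
14 | (7R,8S,7′S,8′R) bis-aldol adduct: ring A (3-bromo, 1-[(E)-2-ethoxycarbonylvinyl]) O4–C8H[C(=O)-(4S)-auxiliary]–C7H(OH)–ring B (3-bromo) O4–C8′H[C(=O)-(4R)-auxiliary]–C7′H(OH)–ring C [3,4-bis(OTBS)] | CCOC(=O)/C=C/c1ccc(O[C@H](C(=O)N2[C@@H](Cc3ccccc3)COC2=O)[C@H](O)c2ccc(O[C@@H](C(=O)N3[C@H](Cc4ccccc4)COC3=O)[C@@H](O)c3ccc(O[Si](C)(C)C(C)(C)C)c(O[Si](C)(C)C(C)(C)C)c3)c(Br)c2)c(Br)c1 | intermediate
15 | (7R,8R,7′S,8′S) tetraol: as 14 with both acyl oxazolidinone groups replaced by CH2OH (C9, C9′) | CCOC(=O)/C=C/c1ccc(O[C@H](CO)[C@H](O)c2ccc(O[C@@H](CO)[C@@H](O)c3ccc(O[Si](C)(C)C(C)(C)C)c(O[Si](C)(C)C(C)(C)C)c3)c(Br)c2)c(Br)c1 | intermediate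
16 | (7R,8R,7′S,8′S) 9,9′-bis-O-(tert-butyldiphenylsilyl) diol with free C7 and C7′ hydroxyls and a bromine at C3 of rings A and B | CCOC(=O)/C=C/c1ccc(O[C@H](CO[Si](c2ccccc2)(c2ccccc2)C(C)(C)C)[C@H](O)c2ccc(O[C@@H](CO[Si](c3ccccc3)(c3ccccc3)C(C)(C)C)[C@@H](O)c3ccc(O[Si](C)(C)C(C)(C)C)c(O[Si](C)(C)C(C)(C)C)c3)c(Br)c2)c(Br)c1 | intermediate
17 | mono-cyclised intermediate: dioxane on ring A closed (O7–C3 of ring A), ring B still a bromo ether with free C7′ hydroxyl | CCOC(=O)/C=C/c1ccc2c(c1)O[C@H](c1ccc(O[C@@H](CO[Si](c3ccccc3)(c3ccccc3)C(C)(C)C)[C@@H](O)c3ccc(O[Si](C)(C)C(C)(C)C)c(O[Si](C)(C)C(C)(C)C)c3)c(Br)c1)[C@@H](CO[Si](c1ccccc1)(c1ccccc1)C(C)(C)C)O2 | intermediate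
18 | mono-cyclised intermediate: dioxane on ring B closed (O7′–C3 of ring B), ring A still a bromo ether with free C7 hydroxyl | CCOC(=O)/C=C/c1ccc(O[C@H](CO[Si](c2ccccc2)(c2ccccc2)C(C)(C)C)[C@H](O)c2ccc3c(c2)O[C@@H](c2ccc(O[Si](C)(C)C(C)(C)C)c(O[Si](C)(C)C(C)(C)C)c2)[C@H](CO[Si](c2ccccc2)(c2ccccc2)C(C)(C)C)O3)c(Br)c1 | intermediate
19 | (7R,8R,7′S,8′S) bis(trans-benzodioxane) ethyl (E)-enoate with 9,9′-bis(OTBDPS) and ring C bis(OTBS) | CCOC(=O)/C=C/c1ccc2c(c1)O[C@H](c1ccc3c(c1)O[C@@H](c1ccc(O[Si](C)(C)C(C)(C)C)c(O[Si](C)(C)C(C)(C)C)c1)[C@H](CO[Si](c1ccccc1)(c1ccccc1)C(C)(C)C)O3)[C@@H](CO[Si](c1ccccc1)(c1ccccc1)C(C)(C)C)O2 | intermediate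
20 | (E)-allylic alcohol corresponding to 19 (four silyl ethers retained) | OC/C=C/c1ccc2c(c1)O[C@H](c1ccc3c(c1)O[C@@H](c1ccc(O[Si](C)(C)C(C)(C)C)c(O[Si](C)(C)C(C)(C)C)c1)[C@H](CO[Si](c1ccccc1)(c1ccccc1)C(C)(C)C)O3)[C@@H](CO[Si](c1ccccc1)(c1ccccc1)C(C)(C)C)O2 | intermediate
21 | (E)-3-[(2R,3R)-3-[(2S,3S)-3-(3,4-dihydroxyphenyl)-2-(hydroxymethyl)-2,3-dihydro-1,4-benzodioxin-6-yl]-2-(hydroxymethyl)-2,3-dihydro-1,4-benzodioxin-6-yl]prop-2-en-1-ol | OC/C=C/c1ccc2c(c1)O[C@H](c1ccc3c(c1)O[C@@H](c1ccc(O)c(O)c1)[C@H](CO)O3)[C@@H](CO)O2 | target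

**Step count and risks**

Total step count: 10. Longest linear sequence: 8 steps (steps 1, 2, 5, 6, 7, 8, 9, 10).

Steps most likely to fail:

1. Step 8. β-Hydride elimination from the benzylic palladium alkoxides (oxidation of the carbinol with loss of bromine) may compete with C–O reductive elimination, or the sequence may stall after the first ring closure. The fallback keeps the same two aryl C–O bonds but reverses the polarity of the arene. From 16, Miyaura borylation (B2pin2, PdCl2(dppf), KOAc, dioxane, 80 °C; acetate is too weak a base to trigger etherification) would give the bis(pinacol boronate) F1. Intramolecular Chan–Lam etherification (Cu(OAc)2, pyridine, 4 Å sieves, O2, CH2Cl2, 25 °C) would then close both rings by transmetalation to divalent copper and reductive elimination from a trivalent copper alkoxide, with no palladium alkoxide involved. This returns to the route at 19.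

2. Step 5. The telescoped second enolisation may be incomplete, or the aldehyde-bearing imide 7 may be enolised by residual boron triflate and self-condense, giving mixtures that are hard to separate. The fallback runs the two aldol reactions as separate, protected operations. From 5 and 7, a single boron aldol with oxidative work-up would give the mono-aldol adduct F2. TESOTf and 2,6-lutidine would convert it into its triethylsilyl ether F3. Enolisation of the remaining aryloxyacetyl imide (Bu2BOTf, iPr2NEt) and addition of 9 would give the silylated bis-aldol adduct F4. PPTS in MeOH would remove only the triethylsilyl group and return to the route at 14.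

3. Step 10. The catecholate freed under basic fluoride may be oxidised by air, and slow cleavage of the two primary silyl ethers would prolong exposure of the sensitive cinnamyl alcohol. The fallback inverts the order of the last two operations. From 19, all four silyl groups would be removed at the robust ester stage with aqueous HF in MeCN to give the ethyl ester tetraol F5. Excess iBu2AlH (THF, −78 to 0 °C) would then reduce the enoate of the unprotected polyol directly, rejoining the route at 21.

**Further compounds**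

F1 | step 8 | bis(pinacol boronate): 16 with both bromine atoms replaced by 4,4,5,5-tetramethyl-1,3,2-dioxaborolan-2-yl | CCOC(=O)/C=C/c1ccc(O[C@H](CO[Si](c2ccccc2)(c2ccccc2)C(C)(C)C)[C@H](O)c2ccc(O[C@@H](CO[Si](c3ccccc3)(c3ccccc3)C(C)(C)C)[C@@H](O)c3ccc(O[Si](C)(C)C(C)(C)C)c(O[Si](C)(C)C(C)(C)C)c3)c(B3OC(C)(C)C(C)(C)O3)c2)c(B2OC(C)(C)C(C)(C)O2)c1
F2 | step 5 | (7R,8S) mono-aldol adduct of imide A with the aldehyde of imide B, free C7 hydroxyl | CCOC(=O)/C=C/c1ccc(O[C@H](C(=O)N2[C@@H](Cc3ccccc3)COC2=O)[C@H](O)c2ccc(OCC(=O)N3[C@H](Cc4ccccc4)COC3=O)c(Br)c2)c(Br)c1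
F3 | step 5 | C7-O-triethylsilyl ether of F2 | CCOC(=O)/C=C/c1ccc(O[C@H](C(=O)N2[C@@H](Cc3ccccc3)COC2=O)[C@H](O[Si](CC)(CC)CC)c2ccc(OCC(=O)N3[C@H](Cc4ccccc4)COC3=O)c(Br)c2)c(Br)c1
F4 | step 5 | C7-O-triethylsilyl ether of bis-aldol adduct 14 (free C7′ hydroxyl) | CCOC(=O)/C=C/c1ccc(O[C@H](C(=O)N2[C@@H](Cc3ccccc3)COC2=O)[C@H](O[Si](CC)(CC)CC)c2ccc(O[C@@H](C(=O)N3[C@H](Cc4ccccc4)COC3=O)[C@@H](O)c3ccc(O[Si](C)(C)C(C)(C)C)c(O[Si](C)(C)C(C)(C)C)c3)c(Br)c2)c(Br)c1
F5 | step 10 | ethyl (E)-3-[(2R,3R)-3-[(2S,3S)-3-(3,4-dihydroxyphenyl)-2-(hydroxymethyl)-2,3-dihydro-1,4-benzodioxin-6-yl]-2-(hydroxymethyl)-2,3-dihydro-1,4-benzodioxin-6-yl]prop-2-enoate | CCOC(=O)/C=C/c1ccc2c(c1)O[C@H](c1ccc3c(c1)O[C@@H](c1ccc(O)c(O)c1)[C@H](CO)O3)[C@@H](CO)O2
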